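**Retrosynthetic overview**

- The route rests on the Z‑trisubstituted alkene C6=C7 (C6–H, C7–CH3; chain numbered from the ester carbon C1 to C10 on ring B), whose sp3 neighbours C5 and C8 are cis. It is a propyne unit, so C7–C8 and C5–C6 are cut together: ring B propyl Grignard reagent 13 + propyne 14 + iodide 12.
- Grignard reagent 13 comes from bromide 9 and alcohol 8; the C8–C10 chain is put on C4 of ring B by opening oxetane with the aryllithium from bromofuran 5.
- Bromofuran 5 comes from carbinol 4, made from furan‑3‑yllithium (ring A) and 4‑bromofuran‑2‑carbaldehyde (ring B), followed by deoxygenation of the linking carbon.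
- Iodide 12 comes from methyl hydrogen (R)‑3‑methylglutarate, which supplies the C3 stereocentre.
- No ring is formed: both furans (ring A, the 3‑substituted furan; ring B, the 2,4‑disubstituted furan) are bought intact.

Key step: step 8

Remark on the chemistry: the descriptor at C3 changes from R (10, 11) to S (12) and back to R (17) only because the CIP priorities of the two arms change; no bond to C3 is made or broken, and the racemic carbinol centre of 4 is erased in step 2.

**Route**

Step 1
Reactants: 1 3‑bromofuran; 2 4‑bromofuran‑2‑carbaldehyde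
Product: 4 racemic (4‑bromofuran‑2‑yl)(furan‑3‑yl)methanol, via furan‑3‑yllithium 3 (not isolated)
Conditions: n‑BuLi, THF, −78 °C; then 2, −78 °C; aq NH4Cl
Reagents that add atoms: none
Why: Bromine–lithium exchange gives furan‑3‑yllithium, configurationally and positionally stable at −78 °C, whose 1,2‑addition to the aldehyde (organolithium addition) is far faster than exchange with the ring bromine of 2; the new carbinol centre is racemic and is removed in step 2.

Step 2
Reactants: 4 racemic (4‑bromofuran‑2‑yl)(furan‑3‑yl)methanol
Product: 5 4‑bromo‑2‑(furan‑3‑ylmethyl)furan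
Conditions: Et3SiH, CF3CO2H, CH2Cl2, −20 °C → 0 °C
Reagents that add atoms: none
Why: Ionic hydrogenation: acid ionises the carbinol to a cation stabilised by both furan rings, which is trapped by hydride from excess Et3SiH at low temperature before it can alkylate another furan.

Step 3
Reactants: 5 4‑bromo‑2‑(furan‑3‑ylmethyl)furan; 6 oxetane
Product: 8 3‑[5‑(furan‑3‑ylmethyl)furan‑3‑yl]propan‑1‑ol, via [5‑(furan‑3‑ylmethyl)furan‑3‑yl]lithium 7 (not isolated)
Conditions: n‑BuLi, THF, −78 °C; then oxetane, BF3·OEt2, −78 °C; then H2O
Reagents that add atoms: none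
Why: Bromine–lithium exchange at −78 °C outruns deprotonation of the furan α‑positions and of the bis‑furyl CH2, and the BF3‑activated oxetane is opened by the aryllithium (Lewis‑acid‑promoted oxetane ring opening) at the same temperature, delivering the three‑carbon C8–C10 chain as a primary alcohol.

Step 4
Reactants: 8 3‑[5‑(furan‑3‑ylmethyl)furan‑3‑yl]propan‑1‑ol
Product: 9 4‑(3‑bromopropyl)‑2‑(furan‑3‑ylmethyl)furan
Conditions: CBr4, PPh3, CH2Cl2, 0 °C
Reagents that add atoms: carbon tetrabromide, BrC(Br)(Br)Br
Why: Appel bromination converts the primary alcohol to the bromide under essentially neutral conditions that the acid‑sensitive furans tolerate.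

Step 5
Reactants: 10 methyl hydrogen (R)‑3‑methylglutarate
Product: 11 methyl (3R)‑5‑hydroxy‑3‑methylpentanoate
Conditions: BH3·SMe2, THF, 0 °C → rt; MeOH
Reagents that add atoms: none
Why: Chemoselective borane reduction: the free carboxylic acid is reduced through its acyloxyborane much faster than the methyl ester, C3 is not involved, and the non‑acidic methanol quench keeps the hydroxy ester from lactonising before it is used crude.

Step 6
Reactants: 11 methyl (3R)‑5‑hydroxy‑3‑methylpentanoate
Product: 12 methyl (3S)‑5‑iodo‑3‑methylpentanoate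
Conditions: I2, PPh3, imidazole, CH2Cl2, 0 °C → rt
Reagents that add atoms: iodine, II
Why: Appel‑type iodination activates the primary hydroxyl as an alkoxyphosphonium ion that iodide displaces by SN2 at C5, faster than lactonisation and without touching the C3 centre.

Step 7
Reactants: 9 4‑(3‑bromopropyl)‑2‑(furan‑3‑ylmethyl)furan
Product: 13 {3‑[5‑(furan‑3‑ylmethyl)furan‑3‑yl]propyl}magnesium bromide (titrated Et2O solution, used directly)
Conditions: Mg turnings (I2 crystal), Et2O, 35 °C
Reagents that add atoms: magnesium, [Mg]
Why: Grignard formation by insertion of magnesium into the primary C–Br bond; the furan C–H bonds and the bis‑furyl CH2 are kinetically inert to an alkylmagnesium at this temperature, and Et2O is chosen because it is the solvent required for the following carbocupration.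

Step 8
Reactants: 13 {3‑[5‑(furan‑3‑ylmethyl)furan‑3‑yl]propyl}magnesium bromide; 14 propyne; 12 methyl (3S)‑5‑iodo‑3‑methylpentanoate
Product: 17 methyl (3R,6Z)‑10‑[5‑(furan‑3‑ylmethyl)furan‑3‑yl]‑3,7‑dimethyldec‑6‑enoate, via alkylcopper 15 (not isolated), via Z‑alkenylcopper 16 (not isolated)
Conditions: CuBr·SMe2, Et2O/Me2S, −45 °C; propyne, −45 °C → −25 °C; then THF, HMPA, P(OEt)3, 12, −30 °C → rt; aq NH4Cl/NH3
Reagents that add atoms: none
Why: Transmetalation of 13 with CuBr·SMe2 gives the monovalent alkylcopper 15 (as its MgBr2 complex), which adds across propyne through a four‑centre syn transition state, the alkyl carbon C8 going to the methyl‑bearing carbon C7 and copper to the terminal carbon C6, so that alkenylcopper 16 carries C8 and copper cis. The closest known reaction type is the Normant carbocupration of a terminal alkyne followed by alkylation of the alkenylcopper with a primary alkyl iodide. With P(OEt)3 as stabilising ligand and HMPA as donor cosolvent, 16 displaces iodide from the unhindered primary C5 of 12 with retention at the sp2 carbon, forming C5–C6. No ring closes and no stereocentre is created; the only stereochemical element set is the C6=C7 geometry, which should be Z because syn addition and retentive alkylation place C5 and C8 on the same side. The step needs regioselectivity (copper prefers the unsubstituted alkyne terminus), geometric integrity (16 is kept at or below −25 °C until the electrophile is present) and chemoselectivity (organocopper species leave the methyl ester, both furans and the C3 centre of 12 alone, so its configuration is carried over unchanged). Iodide 12 is the limiting component, and the 2‑methylalkene from protonation of surplus 16 is much less polar than ester 17 and should be removed by chromatography.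

**Compound list**

1 | 3‑bromofuran | Brc1ccoc1 | starting material
2 | 4‑bromofuran‑2‑carbaldehyde | O=Cc1cc(Br)co1 | starting material
3 | furan‑3‑yllithium (formed in the flask) | [Li]c1ccoc1 | intermediate
4 | (4‑bromofuran‑2‑yl)(furan‑3‑yl)methanol, racemic | OC(c1cc(Br)co1)c1ccoc1 | intermediate
5 | 4‑bromo‑2‑(furan‑3‑ylmethyl)furan | Brc1coc(Cc2ccoc2)c1 | intermediate
6 | oxetane | C1COC1 | starting material
7 | [5‑(furan‑3‑ylmethyl)furan‑3‑yl]lithium (formed in the flask) | [Li]c1coc(Cc2ccoc2)c1 | intermediate
8 | 3‑[5‑(furan‑3‑ylmethyl)furan‑3‑yl]propan‑1‑ol | OCCCc1coc(Cc2ccoc2)c1 | intermediate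
9 | 4‑(3‑bromopropyl)‑2‑(furan‑3‑ylmethyl)furan | BrCCCc1coc(Cc2ccoc2)c1 | intermediate
10 | methyl hydrogen (R)‑3‑methylglutarate, (3R)‑5‑methoxy‑3‑methyl‑5‑oxopentanoic acid | COC(=O)C[C@H](C)CC(=O)O | starting material
11 | methyl (3R)‑5‑hydroxy‑3‑methylpentanoate | COC(=O)C[C@H](C)CCO | intermediate
12 | methyl (3S)‑5‑iodo‑3‑methylpentanoate | COC(=O)C[C@H](C)CCI | intermediate
13 | {3‑[5‑(furan‑3‑ylmethyl)furan‑3‑yl]propyl}magnesium bromide | Br[Mg]CCCc1coc(Cc2ccoc2)c1 | intermediate
14 | propyne | CC#C | starting material
15 | {3‑[5‑(furan‑3‑ylmethyl)furan‑3‑yl]propyl}copper, as its MgBr2 complex (formed in the flask) | [Cu]CCCc1coc(Cc2ccoc2)c1 | intermediate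
16 | {(1Z)‑5‑[5‑(furan‑3‑ylmethyl)furan‑3‑yl]‑2‑methylpent‑1‑en‑1‑yl}copper (formed in the flask) | [Cu]/C=C(/C)CCCc1coc(Cc2ccoc2)c1 | intermediate
17 | methyl (3R,6Z)‑10‑[5‑(furan‑3‑ylmethyl)furan‑3‑yl]‑3,7‑dimethyldec‑6‑enoate | COC(=O)C[C@H](C)CC/C=C(/C)CCCc1coc(Cc2ccoc2)c1 | target

**Step count**

Total: 8 steps. Longest linear sequence: 6 steps (1, 2, 3, 4, 7, 8); the iodide arm (5, 6) joins in step 8.

**Steps most likely to fail**

1. Step 8. The alkylation of alkenylcopper 16 by an unactivated primary iodide may be slower than its thermal decay (protonation, oxidative dimerisation), so that C5–C6 is not formed efficiently. The fallback sets out from 16 (generated as in step 8 from 13 and 14) and from 12, and comes back to the route at 17. Alkenylcopper 16 is quenched at −40 °C with I2 in THF, which should give with retention the alkenyl iodide 2‑(furan‑3‑ylmethyl)‑4‑[(4Z)‑5‑iodo‑4‑methylpent‑4‑en‑1‑yl]furan F1. Separately, 12 is treated with activated zinc dust (Zn, 1,2‑dibromoethane and Me3SiCl activation) in THF/DMA at 40 °C to give [(3S)‑5‑methoxy‑3‑methyl‑5‑oxopentyl]zinc iodide F2. Negishi coupling of F1 with F2 under Pd(dppf)Cl2 in THF at rt to 50 °C, which retains alkene geometry and tolerates the ester, should then give 17. The bond is formed by cross‑coupling at palladium instead of substitution at copper.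

2. Step 3. Aryllithium 7 may be lost by proton transfer (isomerisation to an α‑lithiofuran or quenching by the bis‑furyl CH2), or BF3 may polymerise oxetane and degrade the furans before C–C bond formation. The fallback sets out from 5 and comes back at 8. tert‑Butyldimethyl(prop‑2‑en‑1‑yloxy)silane is hydroborated with 9‑BBN in THF to give 9‑[3‑(tert‑butyldimethylsilyloxy)propyl]‑9‑borabicyclo[3.3.1]nonane F3. This is coupled in the same flask with 5 (B‑alkyl Suzuki–Miyaura coupling; Pd(dppf)Cl2, K3PO4, THF/DMF/H2O, 60 °C) to give tert‑butyl{3‑[5‑(furan‑3‑ylmethyl)furan‑3‑yl]propoxy}dimethylsilane F4. Bu4NF in THF then releases alcohol 8. No organolithium or Lewis acid is involved.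

3. Step 2. The furfuryl‑type cation may alkylate a furan ring of another molecule (oligomerisation), or the acid may open the furans, in competition with hydride capture. The fallback sets out from 4 and comes back at 5. Oxidation of 4 with MnO2 in CH2Cl2 gives (4‑bromofuran‑2‑yl)(furan‑3‑yl)methanone F5. Hydrazine hydrate in diethylene glycol converts it to (4‑bromofuran‑2‑yl)(furan‑3‑yl)methanone hydrazone F6, and KOH at 120 °C → 190 °C (Wolff–Kishner reduction, Huang‑Minlon procedure) should give 5. The deoxygenation then runs entirely under basic conditions, with no cation.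

**Further compounds**

F1 | step 8 | 2‑(furan‑3‑ylmethyl)‑4‑[(4Z)‑5‑iodo‑4‑methylpent‑4‑en‑1‑yl]furan | I/C=C(/C)CCCc1coc(Cc2ccoc2)c1
F2 | step 8 | [(3S)‑5‑methoxy‑3‑methyl‑5‑oxopentyl]zinc iodide | COC(=O)C[C@H](C)CC[Zn]I
F3 | step 3 | 9‑[3‑(tert‑butyldimethylsilyloxy)propyl]‑9‑borabicyclo[3.3.1]nonane | CC(C)(C)[Si](C)(C)OCCCB1C2CCCC1CCC2
F4 | step 3 | tert‑butyl{3‑[5‑(furan‑3‑ylmethyl)furan‑3‑yl]propoxy}dimethylsilane | CC(C)(C)[Si](C)(C)OCCCc1coc(Cc2ccoc2)c1
F5 | step 2 | (4‑bromofuran‑2‑yl)(furan‑3‑yl)methanone | O=C(c1cc(Br)co1)c1ccoc1
F6 | step 2 | (4‑bromofuran‑2‑yl)(furan‑3‑yl)methanone hydrazone | NN=C(c1cc(Br)co1)c1ccoc1
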